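**Assumptions**
- The target has no stereocentres and is achiral. "Single enantiomer" therefore reduces to controlling the two olefin geometries: side chain Z, enone E.
- 2',4'-Dihydroxy-6'-methoxyacetophenone and 4-(allyloxy)benzaldehyde are treated as catalogue compounds.

## Retrosynthetic overview
1. Target ⇒ its tri-O-allyl ether. The last step is a neutral Pd(0) deallylation, because acid would close the Z-allylic tertiary alcohol onto a flanking phenol (2,2-dimethylchromene) and base would close the 2'-OH chalcone to the flavanone.
2. E-enone ⇒ Claisen–Schmidt condensation of a Z-alkenyl acetophenone with 4-(allyloxy)benzaldehyde.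
3. Z-alkene ⇒ Lindlar semihydrogenation of an aryl alkyne, itself from Sonogashira coupling of an aryl iodide with 2-methylbut-3-yn-2-ol. Both are done before the enone exists.
4. Aryl iodide ⇒ C3-iodination, then bis-O-allylation, of 2',4'-dihydroxy-6'-methoxyacetophenone.
5. No ring is formed. Both benzene rings are purchased intact.

## Route

**Step 1**
- Reactants: 1, 2',4'-dihydroxy-6'-methoxyacetophenone; 2, N-iodosuccinimide
- Product: 3, 1-(2,4-dihydroxy-3-iodo-6-methoxyphenyl)ethan-1-one
- Conditions: NIS (1.0 equiv, portionwise), MeCN, 0 °C → rt, dark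
- Reagents that add atoms: N-iodosuccinimide, O=C1CCC(=O)N1I
- Why: This electrophilic aromatic iodination should favour C3, which lies between the two free OH groups, is para to OMe and is less hindered than C5; acid-free conditions prevent iodine migration, and a retained H-5/OMe NOE confirms the site.

**Step 2**
- Reactants: 3; 4, allyl bromide
- Product: 5, 1-[2,4-bis(allyloxy)-3-iodo-6-methoxyphenyl]ethan-1-one
- Conditions: allyl bromide (3 equiv), K2CO3 (4 equiv), DMF, 55 °C
- Reagents that add atoms: allyl bromide, C=CCBr
- Why: Williamson etherification in a polar aprotic solvent gives O-alkylation of both phenols, including the chelated 2-OH on warming, which blocks benzofuran formation in step 3 and phenoxide deactivation in step 5.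

**Step 3**
- Reactants: 5; 6, 2-methylbut-3-yn-2-ol
- Product: 7, 1-[2,4-bis(allyloxy)-3-(3-hydroxy-3-methylbut-1-yn-1-yl)-6-methoxyphenyl]ethan-1-one
- Conditions: 6 (2.5 equiv), PdCl2(PPh3)2 (5 mol %), CuI (10 mol %), Et3N/DMF, degassed, 40–45 °C
- Reagents that add atoms: 2-methylbut-3-yn-2-ol, CC(C)(O)C#C
- Why: In this Sonogashira coupling, copper-acetylide transmetalation at ≤45 °C outruns 5-exo Heck closure onto the O-allyl groups (which needs about 80 °C), and the tertiary amine base does not scavenge allyl groups.

**Step 4**
- Reactants: 7
- Product: 8, 1-{2,4-bis(allyloxy)-3-[(1Z)-3-hydroxy-3-methylbut-1-en-1-yl]-6-methoxyphenyl}ethan-1-one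
- Conditions: H2 (1 atm, stopped at 1.0 equiv uptake), Lindlar catalyst (Pd/CaCO3–Pb), quinoline, EtOAc, rt; quinoline removed by chromatography, no acid wash
- Reagents that add atoms: none (H2 adds hydrogen only)
- Why: Lindlar semihydrogenation delivers both hydrogens syn from the catalyst surface and so sets the Z-alkene, while the more strongly adsorbed alkyne shields the allyl ethers until it is consumed.

**Step 5**
- Reactants: 8; 9, 4-(allyloxy)benzaldehyde
- Product: 10, (2E)-1-{2,4-bis(allyloxy)-3-[(1Z)-3-hydroxy-3-methylbut-1-en-1-yl]-6-methoxyphenyl}-3-[4-(allyloxy)phenyl]prop-2-en-1-one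
- Conditions: 9 (1.2 equiv), KOH (50 % aq, 10 equiv), EtOH, rt, 24–36 h, N2; quench with sat. NH4Cl to pH about 7
- Reagents that add atoms: 4-(allyloxy)benzaldehyde, C=CCOc1ccc(C=O)cc1
- Why: Claisen–Schmidt condensation (crossed aldol, then E1cB loss of water) gives the thermodynamic E-enone, and with every phenol masked there is no flavanone closure while the allyl ethers, Z-alkene and tertiary alcohol are inert to hydroxide.

**Step 6**
- Reactants: 10
- Product: 11, target
- Conditions: Pd(PPh3)4 (10 mol %), N-methylaniline (6 equiv), degassed THF, rt, dark; purify on Sephadex LH-20 or C18 without acid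
- Reagents that add atoms: none
- Why: Tsuji–Trost-type deallylation ionises only the three aryl allyl ethers (phenoxide leaving groups) and passes the allyl groups to a weakly basic amine that is a poor Michael donor, so the unactivated tertiary allylic OH, both olefin geometries and the open chalcone survive.

## Compound list

| No. | Name | SMILES | Role |
|---|---|---|---|
| 1 | 2',4'-dihydroxy-6'-methoxyacetophenone | CC(=O)c1c(O)cc(O)cc1OC | starting material |
| 2 | N-iodosuccinimide | O=C1CCC(=O)N1I | starting material (reagent) |
| 3 | 1-(2,4-dihydroxy-3-iodo-6-methoxyphenyl)ethanone | CC(=O)c1c(OC)cc(O)c(I)c1O | intermediate |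
| 4 | allyl bromide | C=CCBr | starting material (reagent) |
| 5 | 1-[2,4-bis(allyloxy)-3-iodo-6-methoxyphenyl]ethanone | CC(=O)c1c(OC)cc(OCC=C)c(I)c1OCC=C | intermediate |
| 6 | 2-methylbut-3-yn-2-ol | CC(C)(O)C#C | starting material |
| 7 | 1-[2,4-bis(allyloxy)-3-(3-hydroxy-3-methylbut-1-ynyl)-6-methoxyphenyl]ethanone | CC(=O)c1c(OC)cc(OCC=C)c(C#CC(C)(C)O)c1OCC=C | intermediate |
| 8 | 1-{2,4-bis(allyloxy)-3-[(Z)-3-hydroxy-3-methylbut-1-enyl]-6-methoxyphenyl}ethanone | CC(=O)c1c(OC)cc(OCC=C)c(/C=C\C(C)(C)O)c1OCC=C | intermediate |
| 9 | 4-(allyloxy)benzaldehyde | C=CCOc1ccc(C=O)cc1 | starting material |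
| 10 | tri-O-allyl derivative of the target (enone E, side chain Z) | COc1cc(OCC=C)c(/C=C\C(C)(C)O)c(OCC=C)c1C(=O)/C=C/c1ccc(OCC=C)cc1 | intermediate |
| 11 | (2E)-1-{2,4-dihydroxy-3-[(1Z)-3-hydroxy-3-methylbut-1-enyl]-6-methoxyphenyl}-3-(4-hydroxyphenyl)prop-2-en-1-one | COc1cc(O)c(/C=C\C(C)(C)O)c(O)c1C(=O)/C=C/c1ccc(O)cc1 | target |

## Summary
- **Total step count:** 6
- **Longest linear sequence:** 6 (fully linear from 1; compounds 2, 4, 6 and 9 are purchased)

**Three steps most likely to fail**
1. **Step 6, global deallylation.**
   - Risk: the product is labile toward chromene closure and flavanone isomerisation, and Pd could ionise the allylic alcohol.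
   - Fallback: change the protecting-group logic to fluoride-labile silyl ethers.
     - Carry the phenols as TBS ethers and the tertiary OH as a TES ether, and use commercial 4-TBSO-benzaldehyde.
     - Build the enone without hydroxide by LiHMDS aldol followed by mesylation/elimination.
     - Finish with TBAF/AcOH at 0 °C.
2. **Step 4, semihydrogenation.**
   - Risk: the alkyne is hindered and competes with two terminal allyl ethers, and over-reduction is possible.
   - Fallback: bypass the alkyne by Stille coupling of iodide 5 with preformed (Z)-Bu3SnCH=CHC(CH3)2OH. This transfers the Z-olefin with retention and replaces steps 3 and 4.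
3. **Step 1, regioselective mono-iodination.**
   - Risk: C5 iodination or di-iodination.
   - Fallback: make the outcome substrate-controlled, at a cost of one extra step.
     - Mono-allylate the non-chelated 4-OH first.
     - Iodinate ortho to the only remaining free (chelated) 2-OH, which is para to OMe.
     - Allylate the 2-OH to reach compound 5.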